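**The ceiling.** Left-handed product can hold half of the charge, the half that is left-handed substrate, so I reckoned how much of that substrate still stands at the end.

| flask | left-handed substrate | right-handed substrate | partner | precatalyst | temperature | remark | time |
|---|---|---|---|---|---|---|---|
| Monday's | 0.075 M | 0.075 M | 1.5 equiv | 1.2 mol% | 40 °C | run made earlier |  |
| autumn | 0.050 M | 0.050 M | 1.50 equiv | 1.2 mol% | 40 °C |  | 5.0 min |
| spring | 0.050 M | 0.050 M | 1.50 equiv | 1.2 mol% | 60 °C |  | 5.0 min |

Monday's run (percent of the left-handed substrate and right-handed substrate together charged)

| time / s | left-handed substrate / % | left-handed product / % | right-handed product / % | right-handed substrate / % |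
|---|---|---|---|---|
| 10.0 | 41.8 | 8.0 | 0 | 49.0 |
| 20.0 | 31.5 | 19.8 | 1.8 | 49.1 |
| 30.0 | 23.3 | 27.2 | 1.7 | 48.3 |
| 40.0 | 16.8 | 33.3 | 3.4 | 48.3 |
| 50.0 | 12.2 | 39.2 | 4.4 | 47.3 |
| 60.0 | 9.5 | 43.3 | 4.0 | 46.4 |

(standard deviation of a reading: 1 percentage point)

- catalyst is single-handed; left-handed substrate and right-handed substrate are mirror images of each other, charged as a racemate, each of them at the stated concentration
- the earlier runs do not show what temperature does; that part of a forecast is a guess
- no earlier run changes the charge of precatalyst; that part of a forecast is a guess

1. which of these there is most of at the end, counted by the substrate in it, autumn (right-handed product / right-handed substrate / left-handed substrate / left-handed product)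
2. which of these there is most of at the end, counted by the substrate in it, spring (right-handed product / right-handed substrate / left-handed substrate / left-handed product)
3. the largest of these amounts at the end, in percent of the left-handed substrate and right-handed substrate together charged, autumn
4. the largest of these amounts at the end, in percent of the left-handed substrate and right-handed substrate together charged, spring

**First way.** From the left-handed substrate readings of Monday's run, 10.0 s to 60.0 s, I took a pseudo-first-order decay constant k = 0.0296 s⁻¹. Autumn has a third less catalyst and partner. I assumed the rate follows each, which Monday's run cannot show, and so took k as 0.0132 s⁻¹. Over 5.0 min that gives N = 3.95, the number of e-foldings, decay constant times time. Left-handed product is then 49.0%.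

**Second way.** The gap between Monday's left-handed product and the ceiling gave a faster decay, 0.0367 s⁻¹, and so 49.6%. The ways part by 0.60 percentage points. Monday's last pair adds to 52.8%, above the ceiling, so a reading stands high, and a high product reading narrows the gap and inflates k. I kept the first way.

**The rival.** Monday's last readings give a selectivity factor s = 22.2. Dividing N by s leaves 41.9% right-handed substrate in autumn, less than the product. Monday's run does not show what warming does, so I made no reckoning of my own for spring.

**The forecast.** It said left-handed product at 49.5% (47% to 50%) for autumn and left-handed product at 49.9% (46.5% to 50%) for spring, starting from “Each substrate is half of the charge”.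

**The flasks.** Autumn gave left-handed product at 48.0%, spring left-handed product at 49.8%.

    partner + precatalyst → catalyst + spent reagent (k = 0.580 M⁻¹ s⁻¹, Ea = 49.0 kJ mol⁻¹)
    partner + catalyst + left-handed substrate → catalyst + left-handed product (k = 680 M⁻² s⁻¹, Ea = 39.0 kJ mol⁻¹)
    partner + catalyst + right-handed substrate → catalyst + right-handed product (k = 40.0 M⁻² s⁻¹, Ea = 45.0 kJ mol⁻¹)
    (constants at 40 °C)

**What ran.** In autumn the left-handed step had half of its turnover done by 0.807 min, while the right-handed step had 63% of its turnover behind it at 2.50 min. At 5.00 min, 3.9% of the left-handed substrate and 24% of the partner remained, so autumn's real count was 3.24, below my N.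

**Earlier reading.** Autumn read at 2.0 min has N = 1.58, which gives left-handed product 39.7% and right-handed substrate 46.6%. The computed flask holds 40.3% and 45.4%, with right-handed substrate the most.

The numbers in the tables stem from a simulated flask with made-up constants, and the scatter is random.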